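**Assumption:** isofraxidin (7-hydroxy-6,8-dimethoxycoumarin) is bought as a bulk plant-derived coumarin; the target oxirane is (2R,3R) as read from the SMILES, with ArOCH2 trans to the pentenyl chain.

**Retrosynthetic overview**
- The C4–C5 bond of the side chain is cut between a coumarin-bearing epoxy triflate and α-lithiated prenyl phenyl sulfoxide, which acts as a β-hydroxyvinyl anion (a d3 donor at a carbon that is normally an acceptor).
- A [2,3] sulfoxide–sulfenate shift then moves oxygen to the CMe2 carbon and sets the (E)-alkene, so the coupling pot ends at the target.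
- The epoxy triflate comes from the epoxy alcohol, made by Sharpless epoxidation of the (E)-allylic alcohol; this step sets both stereocentres.
- The allylic alcohol comes from SeO2 oxidation of the prenyl ether of isofraxidin; the sulfoxide comes from thiophenol and prenyl bromide.
- Rings: the coumarin bicycle is bought intact; the oxirane is the only ring formed (step 5).

**Route**

Step 1
Reactants: 1 thiophenol; 2 prenyl bromide
Product: 3 prenyl phenyl sulfide
Conditions: K2CO3, acetone, rt
Reagents that add atoms: none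
Why: SN2 S-alkylation of the soft thiolate at the unhindered CH2 of the allylic bromide.

Step 2
Reactants: 3 prenyl phenyl sulfide
Product: 4 prenyl phenyl sulfoxide (racemic at sulfur)
Conditions: NaIO4, MeOH/H2O, 0 °C to rt
Reagents that add atoms: sodium periodate, [Na+].[O-]I(=O)(=O)=O
Why: Periodate sulfide-to-sulfoxide oxidation stops at the sulfoxide and leaves the alkene alone; the sulfur stereocentre is destroyed in step 7, so the racemate is used.

Step 3
Reactants: 5 isofraxidin; 2 prenyl bromide
Product: 6 6,8-dimethoxy-7-(prenyloxy)coumarin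
Conditions: K2CO3, DMF, 50 °C
Reagents that add atoms: none
Why: Williamson etherification of the only phenol; both ortho positions carry OMe, so only O-alkylation is possible.

Step 4
Reactants: 6 6,8-dimethoxy-7-(prenyloxy)coumarin
Product: 7 7-{[(2E)-4-hydroxy-3-methylbut-2-en-1-yl]oxy}-6,8-dimethoxycoumarin
Conditions: SeO2 (20 mol%), tBuOOH (70% aq.), CH2Cl2, rt
Reagents that add atoms: tert-butyl hydroperoxide, CC(C)(C)OO (oxygen relayed through the SeO2 catalyst)
Why: Riley allylic oxidation (ene reaction then [2,3] shift) selectively oxidises the (E)-methyl of a trisubstituted alkene to the (E)-allylic alcohol, while the electron-poor coumarin alkene is inert.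

Step 5
Reactants: 7 (E)-allylic alcohol
Product: 8 7-{[(2R,3R)-3-(hydroxymethyl)-3-methyloxiran-2-yl]methoxy}-6,8-dimethoxycoumarin
Conditions: Ti(OiPr)4 (10 mol%), D-(−)-diisopropyl tartrate (12 mol%), tBuOOH (decane), 4 Å MS, CH2Cl2, −20 °C
Reagents that add atoms: tert-butyl hydroperoxide, CC(C)(C)OO
Why: Katsuki–Sharpless asymmetric epoxidation; L-(+)-tartrate gives (2S,3S) oxiranes from (E)-2-methyl-2-alkenols, so D-(−)-tartrate gives the (2R,3R) oxirane, and the E geometry fixes ArOCH2 trans to CH2OH (≥90% ee expected, upgradable by crystallisation).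

Step 6
Reactants: 8 epoxy alcohol
Product: 9 [(2R,3R)-3-{[(6,8-dimethoxy-2-oxo-2H-chromen-7-yl)oxy]methyl}-2-methyloxiran-2-yl]methyl triflate
Conditions: Tf2O, 2,6-lutidine, CH2Cl2, −78 °C; cold aqueous wash, used crude at once
Reagents that add atoms: triflic anhydride, O=S(=O)(OS(=O)(=O)C(F)(F)F)C(F)(F)F
Why: O-sulfonylation of the primary alcohol without touching either stereocentre; the triflate has no β-hydrogen to eliminate, and the trans aryloxymethyl group cannot reach it intramolecularly.

Step 7
Reactants: 4 prenyl phenyl sulfoxide; 9 epoxy triflate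
Product: 13 target CNP0325711.2 (7-{[(2R,3R)-3-[(2E)-4-hydroxy-4-methylpent-2-en-1-yl]-3-methyloxiran-2-yl]methoxy}-6,8-dimethoxycoumarin), via lithiated sulfoxide 10 (not isolated), via alkylated sulfoxide 11 (not isolated), via allylic sulfenate 12 (not isolated)
Conditions: 4, LiN(iPr)2 (1.0 equiv), THF, −78 °C; cannulate into 9, THF, −78 °C; then P(OMe)3, MeOH, −78 to 45 °C
Reagents that add atoms: none
Why: The sulfinyl-stabilised allyl anion alkylates at its α-carbon (the γ end is blocked by the gem-dimethyl group) by SN2 on the primary triflate, which at −78 °C with inverse addition should outrun attack on the electron-rich coumarin; the Mislow–Evans [2,3] rearrangement with thiophilic cleavage by P(OMe)3 then gives the tertiary alcohol and the (E)-alkene (α-substituent pseudo-equatorial in the envelope transition state), leaving the oxirane stereocentres untouched and erasing those at S and the α-carbon.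

**Compound list**
1 | thiophenol | Sc1ccccc1 | starting material
2 | prenyl bromide (1-bromo-3-methylbut-2-ene) | CC(C)=CCBr | starting material
3 | prenyl phenyl sulfide | CC(C)=CCSc1ccccc1 | intermediate
4 | prenyl phenyl sulfoxide (racemic) | CC(C)=CCS(=O)c1ccccc1 | intermediate
5 | isofraxidin (7-hydroxy-6,8-dimethoxy-2H-chromen-2-one) | COc1cc2ccc(=O)oc2c(OC)c1O | starting material
6 | 6,8-dimethoxy-7-[(3-methylbut-2-en-1-yl)oxy]-2H-chromen-2-one | COc1cc2ccc(=O)oc2c(OC)c1OCC=C(C)C | intermediate
7 | 7-{[(2E)-4-hydroxy-3-methylbut-2-en-1-yl]oxy}-6,8-dimethoxy-2H-chromen-2-one | COc1cc2ccc(=O)oc2c(OC)c1OC/C=C(\C)CO | intermediate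
8 | 7-{[(2R,3R)-3-(hydroxymethyl)-3-methyloxiran-2-yl]methoxy}-6,8-dimethoxy-2H-chromen-2-one | COc1cc2ccc(=O)oc2c(OC)c1OC[C@H]1O[C@]1(C)CO | intermediate
9 | [(2R,3R)-3-{[(6,8-dimethoxy-2-oxo-2H-chromen-7-yl)oxy]methyl}-2-methyloxiran-2-yl]methyl trifluoromethanesulfonate | COc1cc2ccc(=O)oc2c(OC)c1OC[C@H]1O[C@]1(C)COS(=O)(=O)C(F)(F)F | intermediate
10 | α-lithio prenyl phenyl sulfoxide | CC(C)=CC([Li])S(=O)c1ccccc1 | intermediate
11 | α-alkylated allylic sulfoxide (oxirane 2R,3R; mixture at S and at the S-bearing carbon) | COc1cc2ccc(=O)oc2c(OC)c1OC[C@H]1O[C@]1(C)CC(C=C(C)C)S(=O)c1ccccc1 | intermediate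
12 | (E)-allylic benzenesulfenate of the target alcohol | COc1cc2ccc(=O)oc2c(OC)c1OC[C@H]1O[C@]1(C)C/C=C/C(C)(C)OSc1ccccc1 | intermediate
13 | 7-{[(2R,3R)-3-[(2E)-4-hydroxy-4-methylpent-2-en-1-yl]-3-methyloxiran-2-yl]methoxy}-6,8-dimethoxy-2H-chromen-2-one | COc1cc2ccc(=O)oc2c(OC)c1OC[C@H]1O[C@]1(C)C/C=C/C(C)(C)O | target

**Count**
Total steps: 7. Longest linear sequence: 5 (steps 3–7, from isofraxidin).

**Steps most likely to fail, with fallbacks**

Step 7 (the anion may attack the coumarin lactone or C4 instead of the triflate). The fallback sets out from 4 and returns at 13, keeping the coumarin out of the carbanion step. Prenyl acetate (bought, CC(C)=CCOC(C)=O) is oxidised with SeO2/tBuOOH to (E)-4-hydroxy-3-methylbut-2-en-1-yl acetate F1. CBr4/PPh3 converts it to (E)-4-bromo-3-methylbut-2-en-1-yl acetate F2. Lithiated 4 (that is, 10) alkylates F2 at −78 °C in THF to the α-alkylated sulfoxide acetate F3. P(OMe)3 and K2CO3 in MeOH take F3 through the allylic sulfenate acetate F4, and with loss of the acetate give (2E,5E)-3,7-dimethylocta-2,5-diene-1,7-diol F5. Sharpless epoxidation (Ti(OiPr)4, D-(−)-diisopropyl tartrate, tBuOOH) acts only on the primary allylic alcohol, since tertiary allylic alcohols react very slowly, and gives [(2R,3R)-3-[(2E)-4-hydroxy-4-methylpent-2-en-1-yl]-3-methyloxiran-2-yl]methanol F6. Mitsunobu etherification of F6 with isofraxidin 5 (PPh3, diisopropyl azodicarboxylate, THF) gives 13.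

Step 6 (the epoxy triflate may decompose or be displaced too slowly at its neopentyl-type carbon). The fallback sets out from 7 and returns at 13, making the C–C bond before the oxirane exists. CBr4/PPh3 converts 7 to the allylic bromide 7-{[(2E)-4-bromo-3-methylbut-2-en-1-yl]oxy}-6,8-dimethoxycoumarin F7, a stable and fast SN2 partner. Alkylation with 10 at −78 °C gives the alkylated sulfoxide F8. P(OMe)3/MeOH takes F8 through the sulfenate F9 to the dienyl ether 7-{[(2E,5E)-7-hydroxy-3,7-dimethylocta-2,5-dien-1-yl]oxy}-6,8-dimethoxycoumarin F10. Shi epoxidation (D-fructose-derived ketone, KHSO5 as Oxone, K2CO3, MeCN/dimethoxymethane/H2O, 0 °C) of the more electron-rich trisubstituted alkene is expected to give the (2R,3R) oxirane 13; site selectivity over the disubstituted alkene is the open point.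

Step 4 (modest yield, over-oxidation to the enal, allyl aryl ether cleavage). The fallback sets out from 5 and returns at 7, replacing steps 3 and 4. Isofraxidin 5 and 2-methyl-2-vinyloxirane (isoprene monoxide, bought) react under Pd(PPh3)4 catalysis (zerovalent palladium) in THF at 40 °C. This is a Tsuji–Trost opening; under equilibrating conditions the phenoxide ends on the unsubstituted terminus of the π-allyl and gives the linear (E)-1,4-adduct 7 directly. New compound: none F0.

**Further compounds**
F1 | step 7 | (E)-4-hydroxy-3-methylbut-2-en-1-yl acetate | CC(=O)OC/C=C(\C)CO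
F2 | step 7 | (E)-4-bromo-3-methylbut-2-en-1-yl acetate | CC(=O)OC/C=C(\C)CBr
F3 | step 7 | (E)-3,7-dimethyl-5-(phenylsulfinyl)octa-2,6-dien-1-yl acetate (diastereomer mixture) | CC(=O)OC/C=C(\C)CC(C=C(C)C)S(=O)c1ccccc1
F4 | step 7 | (2E,5E)-3,7-dimethyl-7-[(phenylsulfanyl)oxy]octa-2,5-dien-1-yl acetate | CC(=O)OC/C=C(\C)C/C=C/C(C)(C)OSc1ccccc1
F5 | step 7 | (2E,5E)-3,7-dimethylocta-2,5-diene-1,7-diol | OC/C=C(\C)C/C=C/C(C)(C)O
F6 | step 7 | [(2R,3R)-3-[(2E)-4-hydroxy-4-methylpent-2-en-1-yl]-3-methyloxiran-2-yl]methanol | OC[C@H]1O[C@]1(C)C/C=C/C(C)(C)O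
F7 | step 6 | 7-{[(2E)-4-bromo-3-methylbut-2-en-1-yl]oxy}-6,8-dimethoxy-2H-chromen-2-one | COc1cc2ccc(=O)oc2c(OC)c1OC/C=C(\C)CBr
F8 | step 6 | 7-{[(2E)-3,7-dimethyl-5-(phenylsulfinyl)octa-2,6-dien-1-yl]oxy}-6,8-dimethoxy-2H-chromen-2-one (diastereomer mixture) | COc1cc2ccc(=O)oc2c(OC)c1OC/C=C(\C)CC(C=C(C)C)S(=O)c1ccccc1
F9 | step 6 | 7-{[(2E,5E)-3,7-dimethyl-7-[(phenylsulfanyl)oxy]octa-2,5-dien-1-yl]oxy}-6,8-dimethoxy-2H-chromen-2-one | COc1cc2ccc(=O)oc2c(OC)c1OC/C=C(\C)C/C=C/C(C)(C)OSc1ccccc1
F10 | step 6 | 7-{[(2E,5E)-7-hydroxy-3,7-dimethylocta-2,5-dien-1-yl]oxy}-6,8-dimethoxy-2H-chromen-2-one | COc1cc2ccc(=O)oc2c(OC)c1OC/C=C(\C)C/C=C/C(C)(C)O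
F0 | step 4 | none | none
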